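The 2,3,4,7-tetrahydrooxepine (O1, quaternary C2, C3, C4, C5=C6, C7) is disconnected to a 3,4-dihydro-2H-pyran that lacks C6. In the forward sense dibromocarbene is added to the enol ether, and silver-assisted electrocyclic opening of the 7,7-dibromo-2-oxabicyclo[4.1.0]heptane inserts that carbon between the two enol-ether carbons: in one operation the oxane becomes the oxepine, C6 appears as a vinyl bromide (handle for the side chain) and C7 as an oxocarbenium ion, later reduced to O–CH2. The C2 stereocentre is set beforehand by a Cu(OTf)2/bis(oxazoline)-catalysed Mukaiyama aldol addition to an α-keto ester and is a spectator. The feature exploited is the allylic ether unit O1–C7H2–C6(R)=C5H of the oxepine ring.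

Key step: step 9

Assumption: the Cu(OTf)2/bis(oxazoline) aldol addition is taken to follow the facial sense known for pyruvate esters (si-face attack with the (S,S)-ligand), which gives the (S) centre of the target; if the sense were opposite, the (R,R)-ligand would be used.

Abbreviations: TBS = tert-butyldimethylsilyl; TMSE = 2-(trimethylsilyl)ethyl; Ar = 2,5-bis(TBS-oxy)phenyl. Compounds 13, 14, 16 and 18 are mixtures of diastereomers at centres that later steps destroy; C2 is (S) throughout.

Step 1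
Reactants: 1 oxalyl chloride; 2 2-(trimethylsilyl)ethanol
Product: 3 bis[2-(trimethylsilyl)ethyl] oxalate
Conditions: 2 (2.1 equiv), pyridine, CH2Cl2, 0 °C → rt
Reagents that add atoms: none
Why: Twofold acylation of a primary alcohol by an acid chloride with pyridine as acid scavenger gives the diester that carries the fluoride-labile ester group needed at the end.

Step 2
Reactants: 4 5-bromopent-1-ene; 3 bis[2-(trimethylsilyl)ethyl] oxalate
Product: 6 TMSE 2-oxohept-6-enoate, via pent-4-enylmagnesium bromide 5 (not isolated)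
Conditions: Mg, THF, rt; then added to 3 (1.5 equiv), THF–Et2O, −78 °C; aq. NH4Cl
Reagents that add atoms: magnesium, [Mg] (atoms kept only in intermediate 5)
Why: Mono-addition of a Grignard reagent to an oxalate diester, in which the chelated tetrahedral adduct is stable at −78 °C and collapses to the α-keto ester only on work-up, so a second addition is avoided.

Step 3
Reactants: 7 2',5'-dihydroxyacetophenone
Product: 8 2',5'-bis(TBS-oxy)acetophenone
Conditions: TBSCl (2.5 equiv), imidazole, DMF, rt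
Reagents that add atoms: tert-butyldimethylsilyl chloride, CC(C)(C)[Si](C)(C)Cl
Why: Standard imidazole-promoted silylation of both phenols gives ethers that resist mild acid and are removed by fluoride in the last step.

Step 4
Reactants: 8 2',5'-bis(TBS-oxy)acetophenone
Product: 9 1-Ar-1-(trimethylsilyloxy)ethene
Conditions: TMSOTf, Et3N, CH2Cl2, 0 °C
Reagents that add atoms: trimethylsilyl trifluoromethanesulfonate, C[Si](C)(C)OS(=O)(=O)C(F)(F)F
Why: Soft enolisation of the methyl ketone (O-silylation, then deprotonation by the amine) gives the only possible enol silane.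

Step 5
Reactants: 6 TMSE 2-oxohept-6-enoate; 9 1-Ar-1-(trimethylsilyloxy)ethene
Product: 11 TMSE (S)-2-(2-Ar-2-oxoethyl)-2-hydroxyhept-6-enoate, via trimethylsilyl ether of the aldol adduct 10 (not isolated)
Conditions: Cu(OTf)2 (10 mol %), 2,2'-(propane-2,2-diyl)bis[(4S)-4-tert-butyl-4,5-dihydrooxazole] (11 mol %), THF, −78 °C; then 1 M HCl, THF, 0 °C
Reagents that add atoms: none
Why: Catalytic enantioselective Mukaiyama aldol addition to an α-keto ester held as a five-membered chelate on divalent copper, in which the tert-butyl groups of the (S,S)-ligand should leave only the si face of the ketone open and so set the (S) quaternary carbinol centre.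

Step 6
Reactants: 11 TMSE (S)-2-(2-Ar-2-oxoethyl)-2-hydroxyhept-6-enoate
Product: 13 TMSE (2S)-2-(2-Ar-2-oxoethyl)-6-hydroxytetrahydro-2H-pyran-2-carboxylate (mixture of anomers), via hydroxy aldehyde 12 (not isolated)
Conditions: O3, CH2Cl2, −78 °C (TLC control); then PPh3, −78 °C → rt
Reagents that add atoms: ozone, [O-][O+]=O
Why: Ozonolysis with reductive work-up cleaves the only alkene, and the resulting δ-hydroxy aldehyde should close spontaneously to the six-membered lactol.

Step 7
Reactants: 13 TMSE (2S)-2-(2-Ar-2-oxoethyl)-6-hydroxytetrahydro-2H-pyran-2-carboxylate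
Product: 15 TMSE (S)-2-(2-Ar-2-oxoethyl)-3,4-dihydro-2H-pyran-2-carboxylate, via anomeric methanesulfonate 14 (not isolated)
Conditions: MsCl, Et3N, CH2Cl2, −20 °C → 40 °C
Reagents that add atoms: methanesulfonyl chloride, CS(=O)(=O)Cl (atoms kept only in intermediate 14)
Why: Lactol dehydration by way of the anomeric sulfonate, as in glycal syntheses from 2-deoxy lactols, can only place the double bond at C5=C6 because C2 is quaternary, and the weak amine base should leave the β-alkoxy ketone untouched.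

Step 8
Reactants: 15 TMSE (S)-2-(2-Ar-2-oxoethyl)-3,4-dihydro-2H-pyran-2-carboxylate
Product: 16 TMSE (3S)-3-(2-Ar-2-oxoethyl)-7,7-dibromo-2-oxabicyclo[4.1.0]heptane-3-carboxylate (both cis-fused diastereomers)
Conditions: PhHgCBr3 (1.5 equiv), benzene, 80 °C
Reagents that add atoms: phenyl(tribromomethyl)mercury, BrC(Br)(Br)[Hg]c1ccccc1
Why: Cheletropic addition of dibromocarbene, released under neutral conditions from PhHgCBr3 (Seyferth reagent), to the electron-rich enol ether spares the enolisable ketone, the silyl ethers and the ester, and both face isomers (as well as any adduct that has already opened thermally) converge in step 9.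

Step 9
Reactants: 16 TMSE (3S)-3-(2-Ar-2-oxoethyl)-7,7-dibromo-2-oxabicyclo[4.1.0]heptane-3-carboxylate
Product: 18 TMSE (2S)-2-(2-Ar-2-oxoethyl)-6-bromo-7-methoxy-2,3,4,7-tetrahydrooxepine-2-carboxylate (C7 epimers), via bromoallyl oxocarbenium ion 17 (not isolated)
Conditions: AgOTf (1.5 equiv), 2,6-lutidine, MeOH–CH2Cl2, 0 °C → rt
Reagents that add atoms: methanol, CO
Why: Silver ion abstracts the endo bromide (the one syn to the oxane ring) while the C1–C6 bond shared by the three- and six-membered rings cleaves in a disrotatory two-electron electrocyclic opening of the incipient cyclopropyl cation (Woodward–Hoffmann–DePuy rule), pushed by a lone pair of the ring oxygen, so that the oxane of 16 becomes the seven-membered bromoallyl oxocarbenium ion 17, which methanol captures at C7. The closest known reaction type is the silver- or heat-promoted ring enlargement of dihalocarbene adducts of dihydropyrans and glycals to 2-alkoxy-3-halo-tetrahydrooxepines. No ring is closed by a cyclisation, since the seven-membered ring arises by scission of the internal cyclopropane bond, so no Baldwin mode applies, and the cis ring alkene follows from the inward rotation that the bicyclic frame enforces. The only new stereocentre, the acetal carbon C7, is not controlled and need not be, because step 10 removes it, while C2 takes no part and keeps its (S) configuration. The step needs ionisation of the endo and not the exo C–Br bond, which the ring fusion secures for both diastereomers of 16 because only the cis,cis allyl cation fits the ring, and it needs capture at C7 and not at C5, which the oxocarbenium character of C7 favours (a C5 adduct would in any case be ionised again by the Lewis acid of step 10 and so converge on the same product). The buffered, non-basic medium should spare the β-alkoxy ketone, the aryl silyl ethers and the ester.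

Step 10
Reactants: 18 TMSE (2S)-2-(2-Ar-2-oxoethyl)-6-bromo-7-methoxy-2,3,4,7-tetrahydrooxepine-2-carboxylate
Product: 19 TMSE (S)-2-(2-Ar-2-oxoethyl)-6-bromo-2,3,4,7-tetrahydrooxepine-2-carboxylate
Conditions: Et3SiH (3 equiv), BF3·OEt2 (1.5 equiv), CH2Cl2, −78 → −40 °C
Reagents that add atoms: none
Why: Ionic hydrogenation of the allylic acetal, in which BF3 removes methoxide and the silane should deliver hydride to the oxygen-bearing terminus of the transient allyl cation as in Ferrier-type reductions, gives the O–C7H2 group with the C5=C6 alkene in place, and at low temperature the aryl ketone is expected to survive.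

Step 11
Reactants: 20 tert-butyldimethyl(prop-2-yn-1-yloxy)silane
Product: 23 (E)-5-(TBS-oxy)-4-methylpent-3-en-1-ol, via alkenyldimethylalane 21 (not isolated), via lithium alkenylbutyldimethylalanate 22 (not isolated)
Conditions: Me3Al (2.5 equiv), Cp2ZrCl2 (25 mol %), CH2Cl2, rt; solvent exchange to THF; n-BuLi, −78 °C; ethylene oxide, −78 °C → rt; aq. NH4Cl, aq. potassium sodium tartrate
Reagents that add atoms: trimethylaluminium, C[Al](C)C; ethylene oxide, C1CO1; n-butyllithium, [Li]CCCC (atoms kept only in intermediate 22)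
Why: Zirconium-catalysed carboalumination of the terminal alkyne (Negishi) adds methyl and aluminium syn, and the derived alanate opens ethylene oxide with retention at the alkenyl carbon, so the new chain ends up cis to methyl and trans to CH2O, the (E) geometry of the target.

Step 12
Reactants: 23 (E)-5-(TBS-oxy)-4-methylpent-3-en-1-ol
Product: 24 (E)-tert-butyl[(5-iodo-2-methylpent-2-en-1-yl)oxy]dimethylsilane
Conditions: I2, PPh3, imidazole, CH2Cl2, 0 °C
Reagents that add atoms: iodine, II
Why: Appel-type iodination (Garegg–Samuelsson conditions) displaces the primary alkoxyphosphonium by iodide without touching the alkene or the silyl ether.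

Step 13
Reactants: 24 (E)-tert-butyl[(5-iodo-2-methylpent-2-en-1-yl)oxy]dimethylsilane; 19 TMSE (S)-2-(2-Ar-2-oxoethyl)-6-bromo-2,3,4,7-tetrahydrooxepine-2-carboxylate
Product: 26 TMSE (S)-2-(2-Ar-2-oxoethyl)-6-[(E)-5-(TBS-oxy)-4-methylpent-3-enyl]-2,3,4,7-tetrahydrooxepine-2-carboxylate, via alkylzinc iodide 25 (not isolated)
Conditions: Zn dust, LiCl, THF, 40 °C; then 19, PdCl2(dppf) (5 mol %), THF, 45 °C
Reagents that add atoms: zinc, [Zn] (atoms kept only in intermediate 25)
Why: Negishi coupling of a primary alkylzinc iodide and an alkenyl bromide on zerovalent palladium needs no base, so the β-alkoxy ketone, the ester and the silyl ethers should be tolerated, and the bidentate ligand suppresses β-hydride elimination.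

Step 14
Reactants: 26 TMSE (S)-2-(2-Ar-2-oxoethyl)-6-[(E)-5-(TBS-oxy)-4-methylpent-3-enyl]-2,3,4,7-tetrahydrooxepine-2-carboxylate
Product: 27 TMSE (S)-2-(2-Ar-2-oxoethyl)-6-[(E)-5-hydroxy-4-methylpent-3-enyl]-2,3,4,7-tetrahydrooxepine-2-carboxylate
Conditions: PPTS (0.2 equiv), MeOH, rt
Reagents that add atoms: none
Why: Acid-catalysed methanolysis removes the primary alkyl silyl ether selectively, because the aryl silyl ethers are much less basic at oxygen and stay intact under mild acid.

Step 15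
Reactants: 27 TMSE (S)-2-(2-Ar-2-oxoethyl)-6-[(E)-5-hydroxy-4-methylpent-3-enyl]-2,3,4,7-tetrahydrooxepine-2-carboxylate; 28 (E)-4-hydroxycinnamic acid (p-coumaric acid)
Product: 29 TMSE (S)-2-(2-Ar-2-oxoethyl)-6-[(E)-5-[(E)-3-(4-hydroxyphenyl)acryloyloxy]-4-methylpent-3-enyl]-2,3,4,7-tetrahydrooxepine-2-carboxylate
Conditions: 28 (1.5 equiv), PPh3, DIAD, THF, 0 °C → rt
Reagents that add atoms: none
Why: Mitsunobu esterification activates the primary allylic alcohol, and the carboxylic acid, far more acidic than the phenol, should be the nucleophile that attacks the unhindered primary carbon directly, which keeps both (E) alkenes.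

Step 16
Reactants: 29 TMSE (S)-2-(2-Ar-2-oxoethyl)-6-[(E)-5-[(E)-3-(4-hydroxyphenyl)acryloyloxy]-4-methylpent-3-enyl]-2,3,4,7-tetrahydrooxepine-2-carboxylate
Product: 30 (S)-2-[2-(2,5-dihydroxyphenyl)-2-oxoethyl]-6-[(E)-5-[(E)-3-(4-hydroxyphenyl)acryloyloxy]-4-methylpent-3-enyl]-2,3,4,7-tetrahydrooxepine-2-carboxylic acid
Conditions: TASF (5 equiv), DMF, 0 °C → rt; work-up with dilute HCl to pH 3
Reagents that add atoms: none
Why: Anhydrous fluoride cleaves both aryl silyl ethers and fragments the 2-(trimethylsilyl)ethyl ester (loss of ethene) in one operation, under conditions mild enough that the coumarate ester and the β-alkoxy ketone should survive.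

Compound list
1 | oxalyl chloride | O=C(Cl)C(=O)Cl | starting material
2 | 2-(trimethylsilyl)ethanol | C[Si](C)(C)CCO | starting material
3 | bis[2-(trimethylsilyl)ethyl] oxalate | C[Si](C)(C)CCOC(=O)C(=O)OCC[Si](C)(C)C | intermediate
4 | 5-bromopent-1-ene | C=CCCCBr | starting material
5 | pent-4-enylmagnesium bromide | C=CCCC[Mg]Br | intermediate (not isolated)
6 | 2-(trimethylsilyl)ethyl 2-oxohept-6-enoate | C=CCCCC(=O)C(=O)OCC[Si](C)(C)C | intermediate
7 | 2',5'-dihydroxyacetophenone | CC(=O)c1cc(O)ccc1O | starting material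
8 | 2',5'-bis(tert-butyldimethylsilyloxy)acetophenone | CC(=O)c1cc(O[Si](C)(C)C(C)(C)C)ccc1O[Si](C)(C)C(C)(C)C | intermediate
9 | 1-[2,5-bis(tert-butyldimethylsilyloxy)phenyl]-1-(trimethylsilyloxy)ethene | C=C(O[Si](C)(C)C)c1cc(O[Si](C)(C)C(C)(C)C)ccc1O[Si](C)(C)C(C)(C)C | intermediate
10 | 2-(trimethylsilyl)ethyl (S)-2-{2-[2,5-bis(TBS-oxy)phenyl]-2-oxoethyl}-2-(trimethylsilyloxy)hept-6-enoate | C=CCCC[C@](CC(=O)c1cc(O[Si](C)(C)C(C)(C)C)ccc1O[Si](C)(C)C(C)(C)C)(C(=O)OCC[Si](C)(C)C)O[Si](C)(C)C | intermediate (not isolated)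
11 | 2-(trimethylsilyl)ethyl (S)-2-{2-[2,5-bis(TBS-oxy)phenyl]-2-oxoethyl}-2-hydroxyhept-6-enoate | C=CCCC[C@](CC(=O)c1cc(O[Si](C)(C)C(C)(C)C)ccc1O[Si](C)(C)C(C)(C)C)(C(=O)OCC[Si](C)(C)C)O | intermediate
12 | 2-(trimethylsilyl)ethyl (S)-2-{2-[2,5-bis(TBS-oxy)phenyl]-2-oxoethyl}-2-hydroxy-6-oxohexanoate | O=CCCC[C@](CC(=O)c1cc(O[Si](C)(C)C(C)(C)C)ccc1O[Si](C)(C)C(C)(C)C)(C(=O)OCC[Si](C)(C)C)O | intermediate (not isolated)
13 | 2-(trimethylsilyl)ethyl (2S)-2-{2-[2,5-bis(TBS-oxy)phenyl]-2-oxoethyl}-6-hydroxytetrahydro-2H-pyran-2-carboxylate, anomer mixture | OC1CCC[C@](CC(=O)c2cc(O[Si](C)(C)C(C)(C)C)ccc2O[Si](C)(C)C(C)(C)C)(C(=O)OCC[Si](C)(C)C)O1 | intermediate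
14 | 2-(trimethylsilyl)ethyl (2S)-2-{2-[2,5-bis(TBS-oxy)phenyl]-2-oxoethyl}-6-(methanesulfonyloxy)tetrahydro-2H-pyran-2-carboxylate | CS(=O)(=O)OC1CCC[C@](CC(=O)c2cc(O[Si](C)(C)C(C)(C)C)ccc2O[Si](C)(C)C(C)(C)C)(C(=O)OCC[Si](C)(C)C)O1 | intermediate (not isolated)
15 | 2-(trimethylsilyl)ethyl (S)-2-{2-[2,5-bis(TBS-oxy)phenyl]-2-oxoethyl}-3,4-dihydro-2H-pyran-2-carboxylate | C1=CCC[C@](CC(=O)c2cc(O[Si](C)(C)C(C)(C)C)ccc2O[Si](C)(C)C(C)(C)C)(C(=O)OCC[Si](C)(C)C)O1 | intermediate
16 | 2-(trimethylsilyl)ethyl (3S)-3-{2-[2,5-bis(TBS-oxy)phenyl]-2-oxoethyl}-7,7-dibromo-2-oxabicyclo[4.1.0]heptane-3-carboxylate, both cis-fused diastereomers | BrC1(Br)C2CC[C@](CC(=O)c3cc(O[Si](C)(C)C(C)(C)C)ccc3O[Si](C)(C)C(C)(C)C)(C(=O)OCC[Si](C)(C)C)OC12 | intermediate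
17 | (S)-configured 6-bromo-2,3,4-trihydrooxepin-1-ium (bromoallyl oxocarbenium ion) bearing the C2 substituents | BrC1=CCC[C@](CC(=O)c2cc(O[Si](C)(C)C(C)(C)C)ccc2O[Si](C)(C)C(C)(C)C)(C(=O)OCC[Si](C)(C)C)[O+]=C1 | intermediate (not isolated)
18 | 2-(trimethylsilyl)ethyl (2S)-2-{2-[2,5-bis(TBS-oxy)phenyl]-2-oxoethyl}-6-bromo-7-methoxy-2,3,4,7-tetrahydrooxepine-2-carboxylate, C7 epimers | BrC1=CCC[C@](CC(=O)c2cc(O[Si](C)(C)C(C)(C)C)ccc2O[Si](C)(C)C(C)(C)C)(C(=O)OCC[Si](C)(C)C)OC1OC | intermediate
19 | 2-(trimethylsilyl)ethyl (S)-2-{2-[2,5-bis(TBS-oxy)phenyl]-2-oxoethyl}-6-bromo-2,3,4,7-tetrahydrooxepine-2-carboxylate | BrC1=CCC[C@](CC(=O)c2cc(O[Si](C)(C)C(C)(C)C)ccc2O[Si](C)(C)C(C)(C)C)(C(=O)OCC[Si](C)(C)C)OC1 | intermediate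
20 | tert-butyldimethyl(prop-2-yn-1-yloxy)silane | C#CCO[Si](C)(C)C(C)(C)C | starting material
21 | dimethyl[(E)-3-(tert-butyldimethylsilyloxy)-2-methylprop-1-enyl]alane | C[Al](C)/C=C(\C)CO[Si](C)(C)C(C)(C)C | intermediate (not isolated)
22 | lithium butyldimethyl[(E)-3-(tert-butyldimethylsilyloxy)-2-methylprop-1-enyl]alanate | [Li+].CCCC[Al-](C)(C)/C=C(\C)CO[Si](C)(C)C(C)(C)C | intermediate (not isolated)
23 | (E)-5-(tert-butyldimethylsilyloxy)-4-methylpent-3-en-1-ol | OCC/C=C(\C)CO[Si](C)(C)C(C)(C)C | intermediate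
24 | (E)-tert-butyl[(5-iodo-2-methylpent-2-en-1-yl)oxy]dimethylsilane | ICC/C=C(\C)CO[Si](C)(C)C(C)(C)C | intermediate
25 | [(E)-5-(tert-butyldimethylsilyloxy)-4-methylpent-3-enyl]zinc iodide | I[Zn]CC/C=C(\C)CO[Si](C)(C)C(C)(C)C | intermediate (not isolated)
26 | 2-(trimethylsilyl)ethyl (S)-2-{2-[2,5-bis(TBS-oxy)phenyl]-2-oxoethyl}-6-[(E)-5-(TBS-oxy)-4-methylpent-3-enyl]-2,3,4,7-tetrahydrooxepine-2-carboxylate | C/C(=C\CCC1=CCC[C@](CC(=O)c2cc(O[Si](C)(C)C(C)(C)C)ccc2O[Si](C)(C)C(C)(C)C)(C(=O)OCC[Si](C)(C)C)OC1)CO[Si](C)(C)C(C)(C)C | intermediate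
27 | 2-(trimethylsilyl)ethyl (S)-2-{2-[2,5-bis(TBS-oxy)phenyl]-2-oxoethyl}-6-[(E)-5-hydroxy-4-methylpent-3-enyl]-2,3,4,7-tetrahydrooxepine-2-carboxylate | C/C(=C\CCC1=CCC[C@](CC(=O)c2cc(O[Si](C)(C)C(C)(C)C)ccc2O[Si](C)(C)C(C)(C)C)(C(=O)OCC[Si](C)(C)C)OC1)CO | intermediate
28 | (E)-4-hydroxycinnamic acid (p-coumaric acid) | OC(=O)/C=C/c1ccc(O)cc1 | starting material
29 | 2-(trimethylsilyl)ethyl (S)-2-{2-[2,5-bis(TBS-oxy)phenyl]-2-oxoethyl}-6-[(E)-5-[(E)-3-(4-hydroxyphenyl)acryloyloxy]-4-methylpent-3-enyl]-2,3,4,7-tetrahydrooxepine-2-carboxylate | C/C(=C\CCC1=CCC[C@](CC(=O)c2cc(O[Si](C)(C)C(C)(C)C)ccc2O[Si](C)(C)C(C)(C)C)(C(=O)OCC[Si](C)(C)C)OC1)COC(=O)/C=C/c1ccc(O)cc1 | intermediate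
30 | (S)-2-[2-(2,5-dihydroxyphenyl)-2-oxoethyl]-6-[(E)-5-[(E)-3-(4-hydroxyphenyl)acryloyloxy]-4-methylpent-3-enyl]-2,3,4,7-tetrahydrooxepine-2-carboxylic acid | C/C(=C\CCC1=CCC[C@](CC(=O)c2cc(O)ccc2O)(C(=O)O)OC1)COC(=O)/C=C/c1ccc(O)cc1 | target

Total step count: 16. Longest linear sequence: 12 steps (steps 1, 2, 5, 6, 7, 8, 9, 10, 13, 14, 15, 16).

Steps most likely to fail

Step 9 (key step). Silver-assisted ionisation may be diverted into proton loss from the bromoallyl cation, giving a bromodiene, or AgOTf and the acid it releases may trigger β-elimination of the ring oxygen next to the ketone. The fallback does without silver and without a free cation in a protic medium. Setting out from 16, the adduct is heated in toluene at 110 °C, so that the same disrotatory ring enlargement takes place thermally and the bromide returns to C7, giving the covalent allylic α-bromo ether 2-(trimethylsilyl)ethyl (2S)-2-{2-[2,5-bis(TBS-oxy)phenyl]-2-oxoethyl}-6,7-dibromo-2,3,4,7-tetrahydrooxepine-2-carboxylate F1. This bromide is then solvolysed in MeOH over solid NaHCO3 at 0 °C, and the route is rejoined at 18.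

Step 5. The hindered ortho-silyloxy aryl enol silane and the long-chain keto ester may show poor facial selectivity or slow catalyst turnover. The fallback uses the class of nucleophile for which this catalyst is best established and forms the aryl ketone afterwards. Setting out from 6, the same Cu(OTf)2/bis(oxazoline) addition is run with 1-(ethylthio)-1-(trimethylsilyloxy)ethene F2 (made from S-ethyl thioacetate with LiN(iPr)2 and TMSCl), which should give, after the acidic work-up of step 5, the thioester 2-(trimethylsilyl)ethyl (S)-2-[2-(ethylthio)-2-oxoethyl]-2-hydroxyhept-6-enoate F3. In parallel, bromohydroquinone is silylated (TBSCl, imidazole) to 2-bromo-1,4-bis(tert-butyldimethylsilyloxy)benzene F4. Magnesium insertion in the presence of ZnCl2 and LiCl in THF converts it into [2,5-bis(tert-butyldimethylsilyloxy)phenyl]zinc chloride F5. Fukuyama coupling of F3 and F5 (PdCl2(PPh3)2, THF–toluene, rt) forms the aryl ketone without base and comes back to the route at 11.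

Step 15. With the unprotected acid 28, O-alkylation of its phenol may compete with ester formation, and the activated allylic alcohol may suffer allylic transposition. The fallback activates the acid instead of the alcohol. Setting out from 28, silylation with TBSCl and imidazole gives tert-butyldimethylsilyl (E)-4-(tert-butyldimethylsilyloxy)cinnamate F6. Its silyl ester is cleaved with AcOH–THF–H2O to give (E)-4-(tert-butyldimethylsilyloxy)cinnamic acid F7. Carbodiimide acylation of 27 with F7 (EDC·HCl, DMAP, CH2Cl2) gives the fully silylated ester 2-(trimethylsilyl)ethyl (S)-2-{2-[2,5-bis(TBS-oxy)phenyl]-2-oxoethyl}-6-[(E)-5-[(E)-3-(4-(TBS-oxy)phenyl)acryloyloxy]-4-methylpent-3-enyl]-2,3,4,7-tetrahydrooxepine-2-carboxylate F8. Under the conditions of step 16, F8 loses all four silicon groups and arrives at 30.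

Further compounds
F1 | step 9 | 2-(trimethylsilyl)ethyl (2S)-2-{2-[2,5-bis(TBS-oxy)phenyl]-2-oxoethyl}-6,7-dibromo-2,3,4,7-tetrahydrooxepine-2-carboxylate | BrC1=CCC[C@](CC(=O)c2cc(O[Si](C)(C)C(C)(C)C)ccc2O[Si](C)(C)C(C)(C)C)(C(=O)OCC[Si](C)(C)C)OC1Br
F2 | step 5 | 1-(ethylthio)-1-(trimethylsilyloxy)ethene | C=C(SCC)O[Si](C)(C)C
F3 | step 5 | 2-(trimethylsilyl)ethyl (S)-2-[2-(ethylthio)-2-oxoethyl]-2-hydroxyhept-6-enoate | C=CCCC[C@](CC(=O)SCC)(C(=O)OCC[Si](C)(C)C)O
F4 | step 5 | 2-bromo-1,4-bis(tert-butyldimethylsilyloxy)benzene | Brc1cc(O[Si](C)(C)C(C)(C)C)ccc1O[Si](C)(C)C(C)(C)C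
F5 | step 5 | [2,5-bis(tert-butyldimethylsilyloxy)phenyl]zinc chloride | Cl[Zn]c1cc(O[Si](C)(C)C(C)(C)C)ccc1O[Si](C)(C)C(C)(C)C
F6 | step 15 | tert-butyldimethylsilyl (E)-4-(tert-butyldimethylsilyloxy)cinnamate | CC(C)(C)[Si](C)(C)OC(=O)/C=C/c1ccc(O[Si](C)(C)C(C)(C)C)cc1
F7 | step 15 | (E)-4-(tert-butyldimethylsilyloxy)cinnamic acid | OC(=O)/C=C/c1ccc(O[Si](C)(C)C(C)(C)C)cc1
F8 | step 15 | 2-(trimethylsilyl)ethyl (S)-2-{2-[2,5-bis(TBS-oxy)phenyl]-2-oxoethyl}-6-[(E)-5-[(E)-3-(4-(TBS-oxy)phenyl)acryloyloxy]-4-methylpent-3-enyl]-2,3,4,7-tetrahydrooxepine-2-carboxylate | C/C(=C\CCC1=CCC[C@](CC(=O)c2cc(O[Si](C)(C)C(C)(C)C)ccc2O[Si](C)(C)C(C)(C)C)(C(=O)OCC[Si](C)(C)C)OC1)COC(=O)/C=C/c1ccc(O[Si](C)(C)C(C)(C)C)cc1
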